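**Plan**

Locants (drimane type): ring A = C1–C5 and C10 (C3 ketone, C4 gem-dimethyl); ring B = C5–C10 (C6 OAc, C7=C8, C8 Me, C9 CH2OAr, C10 Me).
Retrosynthesis: cut the C6 acetate and the C11–O aryl ether, then C3–C4 (ring A, tertiary C4 radical onto a nitrile), then C5–C6 (ring B, carbonyl-ene), then C10–CH3, C10–C1 and C8–C9.
Enabling feature: with C3–C4 open, ring B is a 6-isopropenylcyclohex-2-en-1-ol (O–C6–C5–C4(=CH2)CH3 beside C7=C8, the isopiperitenol pattern), the retron of an ene closure of a (Z)-enal (C6) onto an isobutenyl group (C5=C4).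
Forward: butenolide → C9 (rhodium-catalysed addition) → quaternary C10 (two enolate alkylations) → δ-lactone C11–O–C2(=O)–C1 as temporary ring → ring B (ene) → lactone converted into CH2CH2CN and CH2OH → ring A (hydrogen atom transfer cyclization) → aryl ether, acetate.
Stereochemistry: C9 from (S)-BINAP; C10 by methylation anti to the C9 substituent; C5 and C6 in the ene step under control of the trans-fused lactone; the trans ring fusion follows from C5 and C10.

Key step: step 11

Assumption: lactols 10 and 16 are carried on as mixtures of anomers, because the lactol carbon loses its stereocentre in the following step.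

Step 1
Reactants: 1 but-2-yn-1-ol
Product: 2 (Z)-3-iodobut-2-en-1-ol
Conditions: NaAlH2(OCH2CH2OMe)2, THF, 0 °C to rt; then I2, −78 to 0 °C
Reagents that add atoms: iodine, II
Why: Hydroxyl-directed trans-hydroalumination of the propargylic alcohol puts aluminium on C3 cis to CH2OH and iodinolysis with retention gives the (Z)-iodide, which fixes the geometry of the later C7=C8 bond (reduction–iodination of a propargylic alcohol).

Step 2
Reactants: 2 (Z)-3-iodobut-2-en-1-ol
Product: 3 tert-butyl{[(2Z)-3-iodobut-2-en-1-yl]oxy}dimethylsilane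
Conditions: TBSCl, imidazole, DMF, rt
Reagents that add atoms: tert-butyldimethylsilyl chloride, CC(C)(C)[Si](C)(C)Cl
Why: Imidazole-promoted silylation of the primary alcohol (silyl ether protection) masks C6–OH through the organometallic, enolate and hydride steps.

Step 3
Reactants: 3 tert-butyl{[(2Z)-3-iodobut-2-en-1-yl]oxy}dimethylsilane
Product: 4 tert-butyldimethyl{[(2E)-3-(4,4,5,5-tetramethyl-1,3,2-dioxaborolan-2-yl)but-2-en-1-yl]oxy}silane (boron cis to CH2OSi)
Conditions: B2pin2, PdCl2(PPh3)2, PPh3, KOPh, toluene, 50 °C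
Reagents that add atoms: bis(pinacolato)diboron, CC1(C)OB(OC1(C)C)B1OC(C)(C)C(C)(C)O1
Why: Miyaura borylation of the alkenyl iodide (oxidative addition, boryl transfer from the phenoxide-activated diboron, reductive elimination) proceeds with retention of the double-bond geometry.

Step 4
Reactants: 4 tert-butyldimethyl{[(2E)-3-(4,4,5,5-tetramethyl-1,3,2-dioxaborolan-2-yl)but-2-en-1-yl]oxy}silane; 5 furan-2(5H)-one
Product: 6 (4S)-4-[(2Z)-4-{[tert-butyl(dimethyl)silyl]oxy}but-2-en-2-yl]oxolan-2-one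
Conditions: [Rh(OH)(cod)]2 (2.5 mol %), (S)-BINAP (6 mol %), dioxane/H2O 10:1, 50 °C
Reagents that add atoms: none
Why: Hayashi–Miyaura rhodium-catalysed asymmetric conjugate addition, in which the alkenylrhodium/(S)-BINAP species should add to the butenolide face predicted by the established model for cyclic enones and unsaturated lactones and so set C9 as (S), water protonating the rhodium enolate.

Step 5
Reactants: 6 (4S)-4-[(2Z)-4-{[tert-butyl(dimethyl)silyl]oxy}but-2-en-2-yl]oxolan-2-one; 7 tert-butyl bromoacetate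
Product: 8 tert-butyl [(3R,4S)-4-[(2Z)-4-{[tert-butyl(dimethyl)silyl]oxy}but-2-en-2-yl]-2-oxooxolan-3-yl]acetate (3,4-trans)
Conditions: LiN(SiMe3)2, THF, −78 °C; then 7, −78 to −30 °C
Reagents that add atoms: none
Why: Alkylation of the lactone lithium enolate with the reactive α-bromo ester occurs anti to the C9 substituent (enolate alkylation), and the configuration of this carbon is erased again in step 6.

Step 6
Reactants: 8 tert-butyl [(3R,4S)-4-[(2Z)-4-{[tert-butyl(dimethyl)silyl]oxy}but-2-en-2-yl]-2-oxooxolan-3-yl]acetate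
Product: 9 tert-butyl [(3S,4R)-4-[(2Z)-4-{[tert-butyl(dimethyl)silyl]oxy}but-2-en-2-yl]-3-methyl-2-oxooxolan-3-yl]acetate (methyl trans to the 4-alkenyl group)
Conditions: LiN(SiMe3)2, THF, −78 °C; then MeI, −78 to −20 °C
Reagents that add atoms: methyl iodide, CI
Why: LiN(SiMe3)2 removes the more acidic lactone α-hydrogen in preference to the tert-butyl ester CH2 and methyl iodide attacks the tetrasubstituted enolate on the face anti to the adjacent alkenyl group (1,2-induction in a γ-butyrolactone enolate alkylation), which sets quaternary C10 with methyl trans to C8.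

Step 7
Reactants: 9 tert-butyl [(3S,4R)-4-[(2Z)-4-{[tert-butyl(dimethyl)silyl]oxy}but-2-en-2-yl]-3-methyl-2-oxooxolan-3-yl]acetate
Product: 10 tert-butyl [(3S,4R)-4-[(2Z)-4-{[tert-butyl(dimethyl)silyl]oxy}but-2-en-2-yl]-2-hydroxy-3-methyloxolan-3-yl]acetate (lactol)
Conditions: i-Bu2AlH (1.1 equiv), CH2Cl2, −78 °C; aq. potassium sodium tartrate
Reagents that add atoms: none
Why: i-Bu2AlH at −78 °C stops at the aluminium hemiacetal of the γ-lactone and leaves the hindered tert-butyl ester untouched (partial reduction of a lactone to a lactol).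

Step 8
Reactants: 10 tert-butyl [(3S,4R)-4-[(2Z)-4-{[tert-butyl(dimethyl)silyl]oxy}but-2-en-2-yl]-2-hydroxy-3-methyloxolan-3-yl]acetate
Product: 12 (4R,5R)-5-[(2Z)-4-{[tert-butyl(dimethyl)silyl]oxy}but-2-en-2-yl]-4-methyl-4-(2-methylprop-1-en-1-yl)oxan-2-one, via hydroxy ester 11 (not isolated)
Conditions: i-PrPPh3I, KN(SiMe3)2, THF, 0 °C to rt; then 40 °C
Reagents that add atoms: isopropyltriphenylphosphonium iodide, CC(C)[P+](c1ccccc1)(c1ccccc1)c1ccccc1.[I-]
Why: Wittig olefination of the open hydroxy-aldehyde form of the lactol installs the C5=C4 isobutenyl group and the liberated C11 alkoxide then closes onto the tert-butyl ester (6-exo-trig lactonization), which creates the temporary δ-lactone C11–O–C2(=O)–C1.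

Step 9
Reactants: 12 (4R,5R)-5-[(2Z)-4-{[tert-butyl(dimethyl)silyl]oxy}but-2-en-2-yl]-4-methyl-4-(2-methylprop-1-en-1-yl)oxan-2-one
Product: 13 (4R,5R)-5-[(2Z)-4-hydroxybut-2-en-2-yl]-4-methyl-4-(2-methylprop-1-en-1-yl)oxan-2-one
Conditions: HF·pyridine, pyridine, THF, 0 °C to rt
Reagents that add atoms: none
Why: Buffered HF·pyridine cleaves the primary allylic silyl ether without opening the lactone or touching the alkenes (fluoride desilylation).

Step 10
Reactants: 13 (4R,5R)-5-[(2Z)-4-hydroxybut-2-en-2-yl]-4-methyl-4-(2-methylprop-1-en-1-yl)oxan-2-one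
Product: 14 (2Z)-3-[(3R,4R)-4-methyl-4-(2-methylprop-1-en-1-yl)-6-oxooxan-3-yl]but-2-enal
Conditions: Dess–Martin periodinane, pyridine, CH2Cl2, 0 °C; used at once
Reagents that add atoms: none
Why: Dess–Martin oxidation under pyridine buffering converts the (Z)-allylic alcohol into the (Z)-enal without acid or base strong enough to isomerize C7=C8 or to epimerize C9.

Step 11
Reactants: 14 (2Z)-3-[(3R,4R)-4-methyl-4-(2-methylprop-1-en-1-yl)-6-oxooxan-3-yl]but-2-enal
Product: 15 (4aS,5R,6R,8aR)-6-hydroxy-4a,8-dimethyl-5-(prop-1-en-2-yl)-4a,5,6,8a-tetrahydro-1H-isochromen-3(4H)-one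
Conditions: Me2AlCl (3 equiv), CH2Cl2, −78 to −20 °C; aq. potassium sodium tartrate
Reagents that add atoms: none
Why: Me2AlCl binds the aldehyde oxygen of the (Z)-enal and C5 of the isobutenyl group attacks C6 while an allylic hydrogen of a C4 methyl passes to oxygen through a six-membered, concerted but asynchronous array (intramolecular carbonyl-ene reaction), which leaves the isopropenyl group on C5. The closest known reaction type is the Lewis acid cyclization of neral to isopiperitenol (and of citronellal to isopulegol). Ring B closes as a six-membered ring with C7=C8 inside it and the new C4=CH2 bond outside it. C5 is controlled by the temporary δ-lactone, which holds the enal arm on C9 and the isobutenyl arm on C10 trans-diequatorial with C1 and C11 gauche, so that only the chair closure with the C10 methyl axial and H5 axial on the opposite face (the later trans ring fusion) is possible, the ring-flipped alternative needing C1 and C11 anti. C6 is controlled by the chair-like bicyclic ene array, in which the aluminium-bound oxygen sits equatorial, trans to the isopropenyl group and away from the axial C10 methyl. The step needs attack of C5 at C6 (not conjugate addition or chloride capture of a C4 cation) and the (Z)-geometry that lets C6 reach C5, which the proton-scavenging Me2AlCl and the (Z)-iodide origin of C7=C8 should secure.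

Step 12
Reactants: 15 (4aS,5R,6R,8aR)-6-hydroxy-4a,8-dimethyl-5-(prop-1-en-2-yl)-4a,5,6,8a-tetrahydro-1H-isochromen-3(4H)-one
Product: 16 (4aS,5R,6R,8aR)-4a,8-dimethyl-5-(prop-1-en-2-yl)-3,4,4a,5,6,8a-hexahydro-1H-isochromene-3,6-diol (lactol)
Conditions: i-Bu2AlH (2.3 equiv), CH2Cl2, −78 °C; aq. potassium sodium tartrate
Reagents that add atoms: none
Why: Partial reduction of the δ-lactone with i-Bu2AlH gives the six-membered lactol, which unmasks C2 at the aldehyde level while C11 stays bound as the hemiacetal oxygen.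

Step 13
Reactants: 16 (4aS,5R,6R,8aR)-4a,8-dimethyl-5-(prop-1-en-2-yl)-3,4,4a,5,6,8a-hexahydro-1H-isochromene-3,6-diol
Product: 17 3-[(1S,2R,5R,6R)-5-hydroxy-2-(hydroxymethyl)-1,3-dimethyl-6-(prop-1-en-2-yl)cyclohex-3-en-1-yl]propanenitrile
Conditions: TosMIC, KOt-Bu, DME, −40 °C to rt; then MeOH, 65 °C
Reagents that add atoms: p-toluenesulfonylmethyl isocyanide, Cc1ccc(cc1)S(=O)(=O)C[N+]#[C-]
Why: Van Leusen reductive cyanation, in which the TosMIC anion adds to the open aldehyde form of the lactol, the oxazoline opens and methanolysis with loss of sulfinate and formate gives the one-carbon-homologated nitrile (C3) and frees C11–OH, so that the temporary ring is removed.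

Step 14
Reactants: 17 3-[(1S,2R,5R,6R)-5-hydroxy-2-(hydroxymethyl)-1,3-dimethyl-6-(prop-1-en-2-yl)cyclohex-3-en-1-yl]propanenitrile
Product: 19 (4aS,5R,8R,8aS)-8-hydroxy-5-(hydroxymethyl)-1,1,4a,6-tetramethyl-3,4,4a,5,8,8a-hexahydronaphthalen-2(1H)-one, via ketimine 18 (not isolated)
Conditions: Fe(acac)3 (30 mol %), PhSiH3, EtOH, 60 °C; then AcOH/H2O/THF, rt
Reagents that add atoms: water, O
Why: The iron hydride formed from Fe(acac)3 and PhSiH3 transfers a hydrogen atom to the isopropenyl CH2, the tertiary C4 radical adds 6-exo-dig to the nitrile carbon C3 to close ring A, and reduction, protonation and hydrolysis of the iminyl species give the ketone (hydrogen-atom-transfer-initiated radical cyclization of an alkene onto a nitrile), the ring fusion being trans because C1 and C4 are both equatorial on ring B.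

Step 15
Reactants: 19 (4aS,5R,8R,8aS)-8-hydroxy-5-(hydroxymethyl)-1,1,4a,6-tetramethyl-3,4,4a,5,8,8a-hexahydronaphthalen-2(1H)-one; 20 7-hydroxy-2H-chromen-2-one
Product: 21 7-{[(1R,4R,4aS,8aS)-4-hydroxy-2,5,5,8a-tetramethyl-6-oxo-1,4,4a,5,6,7,8,8a-octahydronaphthalen-1-yl]methoxy}-2H-chromen-2-one
Conditions: PPh3, DIAD, THF, 0 °C to rt
Reagents that add atoms: none
Why: Mitsunobu etherification, in which the acidic phenol displaces the activated primary C11 oxyphosphonium group in an SN2 reaction, whereas the secondary C6–OH, flanked by C5 and the C4 gem-dimethyl group, should be too hindered to be activated.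

Step 16
Reactants: 21 7-{[(1R,4R,4aS,8aS)-4-hydroxy-2,5,5,8a-tetramethyl-6-oxo-1,4,4a,5,6,7,8,8a-octahydronaphthalen-1-yl]methoxy}-2H-chromen-2-one
Product: 22 (1R,4R,4aS,8aS)-3,4a,8,8-tetramethyl-7-oxo-4-{[(2-oxo-2H-chromen-7-yl)oxy]methyl}-1,4,4a,5,6,7,8,8a-octahydronaphthalen-1-yl acetate
Conditions: Ac2O, pyridine, DMAP (cat.), CH2Cl2, rt
Reagents that add atoms: acetic anhydride, CC(=O)OC(C)=O
Why: DMAP-catalysed acylation of the hindered equatorial C6–OH with acetic anhydride gives the acetate and leaves the ketone, the alkene and the coumarin untouched.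

**Compound list**

1 | but-2-yn-1-ol | CC#CCO | starting material
2 | (Z)-3-iodobut-2-en-1-ol | C/C(I)=C/CO | intermediate
3 | tert-butyl{[(2Z)-3-iodobut-2-en-1-yl]oxy}dimethylsilane | C/C(I)=C/CO[Si](C)(C)C(C)(C)C | intermediate
4 | tert-butyldimethyl{[(2E)-3-(4,4,5,5-tetramethyl-1,3,2-dioxaborolan-2-yl)but-2-en-1-yl]oxy}silane (boron cis to CH2OSi) | C/C(B1OC(C)(C)C(C)(C)O1)=C/CO[Si](C)(C)C(C)(C)C | intermediate
5 | furan-2(5H)-one | O=C1C=CCO1 | starting material
6 | (4S)-4-[(2Z)-4-{[tert-butyl(dimethyl)silyl]oxy}but-2-en-2-yl]oxolan-2-one | C/C(=C/CO[Si](C)(C)C(C)(C)C)[C@@H](CO1)CC1=O | intermediate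
7 | tert-butyl bromoacetate | CC(C)(C)OC(=O)CBr | starting material
8 | tert-butyl [(3R,4S)-4-[(2Z)-4-{[tert-butyl(dimethyl)silyl]oxy}but-2-en-2-yl]-2-oxooxolan-3-yl]acetate (3,4-trans) | C/C(=C/CO[Si](C)(C)C(C)(C)C)[C@@H](CO1)[C@@H](CC(=O)OC(C)(C)C)C1=O | intermediate
9 | tert-butyl [(3S,4R)-4-[(2Z)-4-{[tert-butyl(dimethyl)silyl]oxy}but-2-en-2-yl]-3-methyl-2-oxooxolan-3-yl]acetate (methyl trans to the 4-alkenyl group) | C/C(=C/CO[Si](C)(C)C(C)(C)C)[C@@H](CO1)[C@](C)(CC(=O)OC(C)(C)C)C1=O | intermediate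
10 | tert-butyl [(3S,4R)-4-[(2Z)-4-{[tert-butyl(dimethyl)silyl]oxy}but-2-en-2-yl]-2-hydroxy-3-methyloxolan-3-yl]acetate (lactol, both anomers) | C/C(=C/CO[Si](C)(C)C(C)(C)C)[C@@H](CO1)[C@](C)(CC(=O)OC(C)(C)C)C1O | intermediate
11 | tert-butyl (3R,4R,5Z)-7-{[tert-butyl(dimethyl)silyl]oxy}-4-(hydroxymethyl)-3,5-dimethyl-3-(2-methylprop-1-en-1-yl)hept-5-enoate | C/C(=C/CO[Si](C)(C)C(C)(C)C)[C@@H](CO)[C@](C)(CC(=O)OC(C)(C)C)C=C(C)C | intermediate (not isolated)
12 | (4R,5R)-5-[(2Z)-4-{[tert-butyl(dimethyl)silyl]oxy}but-2-en-2-yl]-4-methyl-4-(2-methylprop-1-en-1-yl)oxan-2-one | C/C(=C/CO[Si](C)(C)C(C)(C)C)[C@@H](CO1)[C@](C)(CC1=O)C=C(C)C | intermediate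
13 | (4R,5R)-5-[(2Z)-4-hydroxybut-2-en-2-yl]-4-methyl-4-(2-methylprop-1-en-1-yl)oxan-2-one | C/C(=C/CO)[C@@H](CO1)[C@](C)(CC1=O)C=C(C)C | intermediate
14 | (2Z)-3-[(3R,4R)-4-methyl-4-(2-methylprop-1-en-1-yl)-6-oxooxan-3-yl]but-2-enal | C/C(=C/C=O)[C@@H](CO1)[C@](C)(CC1=O)C=C(C)C | intermediate
15 | (4aS,5R,6R,8aR)-6-hydroxy-4a,8-dimethyl-5-(prop-1-en-2-yl)-4a,5,6,8a-tetrahydro-1H-isochromen-3(4H)-one | O[C@@H]1C=C(C)[C@H]2COC(=O)C[C@]2(C)[C@H]1C(C)=C | intermediate
16 | (4aS,5R,6R,8aR)-4a,8-dimethyl-5-(prop-1-en-2-yl)-3,4,4a,5,6,8a-hexahydro-1H-isochromene-3,6-diol (lactol, both anomers) | O[C@@H]1C=C(C)[C@H]2COC(O)C[C@]2(C)[C@H]1C(C)=C | intermediate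
17 | 3-[(1S,2R,5R,6R)-5-hydroxy-2-(hydroxymethyl)-1,3-dimethyl-6-(prop-1-en-2-yl)cyclohex-3-en-1-yl]propanenitrile | O[C@@H]1C=C(C)[C@@H](CO)[C@](C)(CCC#N)[C@H]1C(C)=C | intermediate
18 | (4aS,5R,8R,8aS)-8-hydroxy-5-(hydroxymethyl)-1,1,4a,6-tetramethyl-3,4,4a,5,8,8a-hexahydronaphthalen-2(1H)-imine | O[C@@H]1C=C(C)[C@@H](CO)[C@]2(C)CCC(=N)C(C)(C)[C@@H]12 | intermediate (not isolated)
19 | (4aS,5R,8R,8aS)-8-hydroxy-5-(hydroxymethyl)-1,1,4a,6-tetramethyl-3,4,4a,5,8,8a-hexahydronaphthalen-2(1H)-one | O[C@@H]1C=C(C)[C@@H](CO)[C@]2(C)CCC(=O)C(C)(C)[C@@H]12 | intermediate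
20 | 7-hydroxy-2H-chromen-2-one (umbelliferone) | Oc1ccc2ccc(=O)oc2c1 | starting material
21 | 7-{[(1R,4R,4aS,8aS)-4-hydroxy-2,5,5,8a-tetramethyl-6-oxo-1,4,4a,5,6,7,8,8a-octahydronaphthalen-1-yl]methoxy}-2H-chromen-2-one | O[C@@H]1C=C(C)[C@@H](COc2ccc3ccc(=O)oc3c2)[C@]2(C)CCC(=O)C(C)(C)[C@@H]12 | intermediate
22 | (1R,4R,4aS,8aS)-3,4a,8,8-tetramethyl-7-oxo-4-{[(2-oxo-2H-chromen-7-yl)oxy]methyl}-1,4,4a,5,6,7,8,8a-octahydronaphthalen-1-yl acetate | CC(=O)O[C@@H]1C=C(C)[C@@H](COc2ccc3ccc(=O)oc3c2)[C@]2(C)CCC(=O)C(C)(C)[C@@H]12 | target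

**Step count and risks**

Total step count: 16. Longest linear sequence: 16 steps (1 to 22); 5, 7 and 20 enter as purchased fragments.

Steps most likely to fail:

1. Step 13. The reductive cyanation may stop at the oxazoline, or lose sulfinate to give an oxazole, and the enolizable open-chain aldehyde may self-condense under KOt-Bu. The fallback sets out from 16 and returns at 17. A Wittig reaction with Ph3P=CHOMe (from MeOCH2PPh3Cl and KN(SiMe3)2) should give the methyl enol ether F6. Dilute aqueous HCl in THF at 0 °C should hydrolyse it to the aldehyde F7. I2 in aqueous NH3/THF should then convert the aldehyde into nitrile 17.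

2. Step 14. Premature reduction of the tertiary C4 radical (net hydrogenation of the isopropenyl group) may outrun the slow 6-exo-dig addition to the nitrile. The fallback sets out from 17 and returns at 19. Markovnikov hydrobromination by hydrogen atom transfer (Co(acac)2, t-BuOOH, Et3SiH, TsBr) should give the tertiary bromide F8. Slow addition of Bu3SnH with AIBN in benzene at 80 °C keeps the hydrogen donor concentration low, so that the radical should cyclize to ketimine 18, which is hydrolysed as in step 14 to 19.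

3. Step 4. Carbometalation of the butenolide by the hindered, trisubstituted alkenylrhodium species may be slow, with protodeboronation and loss of enantioselectivity as the competing processes. The fallback sets out from 3 and returns at 6, with an auxiliary in place of the catalyst. Pd(PPh3)4-catalysed coupling of 3 with BrZnCH2CO2Et should give the ethyl ester F1, and LiOH the acid F2. The pivaloyl mixed anhydride and lithiated (4S)-4-benzyl-1,3-oxazolidin-2-one should give the imide F3. NaN(SiMe3)2 and then 7 should give the alkylated imide F4 (Evans alkylation anti to the benzyl group, which sets C9). LiBH4 should remove the auxiliary to give the hydroxy ester F5, and catalytic KOt-Bu in THF should close it to lactone 6.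

**Further compounds**

F1 | step 4 | ethyl (3Z)-5-{[tert-butyl(dimethyl)silyl]oxy}-3-methylpent-3-enoate | C/C(CC(=O)OCC)=C/CO[Si](C)(C)C(C)(C)C
F2 | step 4 | (3Z)-5-{[tert-butyl(dimethyl)silyl]oxy}-3-methylpent-3-enoic acid | C/C(CC(=O)O)=C/CO[Si](C)(C)C(C)(C)C
F3 | step 4 | (4S)-4-benzyl-3-[(3Z)-5-{[tert-butyl(dimethyl)silyl]oxy}-3-methylpent-3-enoyl]-1,3-oxazolidin-2-one | C/C(CC(=O)N1[C@@H](Cc2ccccc2)COC1=O)=C/CO[Si](C)(C)C(C)(C)C
F4 | step 4 | tert-butyl (3S,4Z)-3-{[(4S)-4-benzyl-2-oxo-1,3-oxazolidin-3-yl]carbonyl}-6-{[tert-butyl(dimethyl)silyl]oxy}-4-methylhex-4-enoate | C/C(=C/CO[Si](C)(C)C(C)(C)C)[C@@H](C(=O)N1[C@@H](Cc2ccccc2)COC1=O)CC(=O)OC(C)(C)C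
F5 | step 4 | tert-butyl (3S,4Z)-6-{[tert-butyl(dimethyl)silyl]oxy}-3-(hydroxymethyl)-4-methylhex-4-enoate | C/C(=C/CO[Si](C)(C)C(C)(C)C)[C@@H](CO)CC(=O)OC(C)(C)C
F6 | step 13 | (1R,4R,5S,6R)-4-(hydroxymethyl)-5-(3-methoxyprop-2-en-1-yl)-3,5-dimethyl-6-(prop-1-en-2-yl)cyclohex-2-en-1-ol (enol ether E/Z mixture) | O[C@@H]1C=C(C)[C@@H](CO)[C@](C)(CC=COC)[C@H]1C(C)=C
F7 | step 13 | 3-[(1S,2R,5R,6R)-5-hydroxy-2-(hydroxymethyl)-1,3-dimethyl-6-(prop-1-en-2-yl)cyclohex-3-en-1-yl]propanal | O[C@@H]1C=C(C)[C@@H](CO)[C@](C)(CCC=O)[C@H]1C(C)=C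
F8 | step 14 | 3-[(1S,2R,5R,6R)-6-(2-bromopropan-2-yl)-5-hydroxy-2-(hydroxymethyl)-1,3-dimethylcyclohex-3-en-1-yl]propanenitrile | O[C@@H]1C=C(C)[C@@H](CO)[C@](C)(CCC#N)[C@H]1C(C)(C)Br
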